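The route disconnects the C1''–C2'' bond of the 2-hydroxy-3-methylbutyl chain on C6 of ring A. The key step exploits the fact that the only stereocentre, the secondary carbinol C2'', lies between an isopropyl group and the benzylic C1'' methylene. A benzylic pinacol boronate of ring A (C5 methyl ether, C7 and C8a MOM ethers, C8 prenyl group) is joined to a sparteine-complexed α-lithiated isobutyl carbamate. One operation forges the C–C bond and sets the S configuration as a C–B bond, which is oxidised afterwards. Ring B and the pyranone ring follow through an acetophenone, a deoxybenzoin and an enaminone.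

Key step: step 5

Remark: the configuration at the transient carbinolamine carbon of 20 and the double-bond geometry of 24 are left undefined, since both are erased in the next event; (−)-sparteine is taken as purchasable in enantiopure form.

Step 1
Reactants: 1 5-methoxyresorcinol
Product: 2 1-methoxy-3,5-bis(methoxymethoxy)benzene
Conditions: NaH, MOMCl, DMF, 0 °C → rt
Reagents that add atoms: chloromethyl methyl ether (MOMCl), COCCl
Why: Double Williamson-type O-alkylation of the two phenoxides should give the bis-MOM ether, which carries the directing groups for the two ring metalations that follow.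

Step 2
Reactants: 2 1-methoxy-3,5-bis(methoxymethoxy)benzene; 3 prenyl bromide (1-bromo-3-methylbut-2-ene)
Product: 6 5-methoxy-1,3-bis(methoxymethoxy)-2-(3-methylbut-2-en-1-yl)benzene, via aryllithium 4 (not isolated), via arylcopper 5 (not isolated)
Conditions: n-BuLi, THF, 0 °C; CuI, −40 °C; 3, −40 °C → rt
Reagents that add atoms: none
Why: Directed ortho-metalation should take place mainly at the ring position flanked by the two chelating MOM ethers, and the arylcopper formed with CuI should be alkylated at the primary carbon of the allylic bromide (copper-mediated SN2 allylation) without allylic transposition.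

Step 3
Reactants: 6 5-methoxy-1,3-bis(methoxymethoxy)-2-(3-methylbut-2-en-1-yl)benzene; 7 2-(chloromethyl)-4,4,5,5-tetramethyl-1,3,2-dioxaborolane
Product: 10 2-{[6-methoxy-2,4-bis(methoxymethoxy)-3-(3-methylbut-2-en-1-yl)phenyl]methyl}-4,4,5,5-tetramethyl-1,3,2-dioxaborolane, via aryllithium 8 (not isolated), via chloromethyl borate complex 9 (not isolated)
Conditions: n-BuLi, TMEDA, THF, −20 → 0 °C; 7, −78 °C → rt
Reagents that add atoms: none
Why: A second directed ortho-metalation can only occur at one of the two symmetry-equivalent ring positions between OMe and OMOM, and the aryllithium adds to boron of 7 to give a borate whose aryl group shifts to carbon with loss of chloride on warming (Matteson homologation).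

Step 4
Reactants: 11 2-methylpropan-1-ol
Product: 12 2-methylpropyl N,N-diisopropylcarbamate
Conditions: NaH, iPr2NCOCl, THF, reflux
Reagents that add atoms: N,N-diisopropylcarbamoyl chloride, CC(C)N(C(C)C)C(Cl)=O
Why: Carbamoylation of the sodium alkoxide (nucleophilic acyl substitution) installs the group that directs α-lithiation and later serves as the leaving group.

Step 5
Reactants: 10 2-{[6-methoxy-2,4-bis(methoxymethoxy)-3-(3-methylbut-2-en-1-yl)phenyl]methyl}-4,4,5,5-tetramethyl-1,3,2-dioxaborolane; 12 2-methylpropyl N,N-diisopropylcarbamate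
Product: 15 2-{(2S)-1-[6-methoxy-2,4-bis(methoxymethoxy)-3-(3-methylbut-2-en-1-yl)phenyl]-3-methylbutan-2-yl}-4,4,5,5-tetramethyl-1,3,2-dioxaborolane, via lithiated carbamate 13 (not isolated), via borate complex 14 (not isolated)
Conditions: 12, s-BuLi, (−)-sparteine, Et2O, −78 °C; 10, −78 °C; MgBr2·OEt2, −78 °C → reflux
Reagents that add atoms: none
Why: s-BuLi/(−)-sparteine removes the pro-S α-proton of 12 (carbamate-directed asymmetric deprotonation) to give the configurationally stable carbenoid 13, which attacks boron of 10 with retention to form borate complex 14. On warming, assisted by MgBr2·OEt2, the benzylic carbon of 14 shifts from boron to C2'' antiperiplanar to the departing carbamate, so the C1''–C2'' bond forms with inversion at carbon in a stereospecific 1,2-metalate rearrangement. The closest known reaction type is the lithiation–borylation of diamine-ligated primary alkyl carbamates with primary and benzylic pinacol boronates, a reagent-controlled variant of the Matteson homologation. No ring is closed. The C2'' stereocentre is set by the diamine alone (pro-S deprotonation, retention at boron capture, inversion in the shift), which should give the S boronate and hence the S carbinol after oxidation with retention. The step needs attack at boron in preference to deprotonation of ring, benzylic or allylic C–H and to any reaction at the alkene, which is secured by preforming 13 with carbamate in slight excess over s-BuLi at −78 °C, by the Lewis acidity of the unhindered primary boronate and by the absence of carbonyl or O–H groups in 10.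

Step 6
Reactants: 15 2-{(2S)-1-[6-methoxy-2,4-bis(methoxymethoxy)-3-(3-methylbut-2-en-1-yl)phenyl]-3-methylbutan-2-yl}-4,4,5,5-tetramethyl-1,3,2-dioxaborolane
Product: 16 (2S)-1-[6-methoxy-2,4-bis(methoxymethoxy)-3-(3-methylbut-2-en-1-yl)phenyl]-3-methylbutan-2-ol
Conditions: H2O2 (30% aq), NaOH (2 M aq), THF, 0 °C → rt
Reagents that add atoms: hydrogen peroxide, OO
Why: Hydroperoxide adds to boron and the secondary alkyl group shifts to oxygen with retention (boronate oxidation), giving the S carbinol while alkaline peroxide leaves the isolated trisubstituted alkene and the MOM ethers untouched.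

Step 7
Reactants: 16 (2S)-1-[6-methoxy-2,4-bis(methoxymethoxy)-3-(3-methylbut-2-en-1-yl)phenyl]-3-methylbutan-2-ol
Product: 17 tert-butyl{[(2S)-1-[6-methoxy-2,4-bis(methoxymethoxy)-3-(3-methylbut-2-en-1-yl)phenyl]-3-methylbutan-2-yl]oxy}dimethylsilane
Conditions: TBSCl, imidazole, DMAP (cat.), DMF, 40 °C
Reagents that add atoms: tert-butyldimethylsilyl chloride (TBSCl), CC(C)(C)[Si](C)(C)Cl
Why: Imidazole-promoted silylation masks the only acidic proton before the next metalation and gives an ether that is later removed in the same acidic operation as the MOM groups.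

Step 8
Reactants: 17 tert-butyl{[(2S)-1-[6-methoxy-2,4-bis(methoxymethoxy)-3-(3-methylbut-2-en-1-yl)phenyl]-3-methylbutan-2-yl]oxy}dimethylsilane; 18 N-methoxy-N-methylacetamide
Product: 21 1-{3-[(2S)-2-(tert-butyldimethylsilyloxy)-3-methylbutyl]-2-methoxy-4,6-bis(methoxymethoxy)-5-(3-methylbut-2-en-1-yl)phenyl}ethan-1-one, via aryllithium 19 (not isolated), via tetrahedral adduct 20 (not isolated)
Conditions: n-BuLi, TMEDA, THF, −20 → 0 °C; 18, −78 → 0 °C; aq NH4Cl
Reagents that add atoms: none
Why: Directed ortho-metalation at the last ring C–H, flanked by OMe and OMOM, followed by acylation through a chelated tetrahedral adduct that collapses only on work-up (Weinreb ketone synthesis) should give the methyl ketone without over-addition.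

Step 9
Reactants: 21 1-{3-[(2S)-2-(tert-butyldimethylsilyloxy)-3-methylbutyl]-2-methoxy-4,6-bis(methoxymethoxy)-5-(3-methylbut-2-en-1-yl)phenyl}ethan-1-one; 22 1-bromo-4-(methoxymethoxy)benzene
Product: 23 1-{3-[(2S)-2-(tert-butyldimethylsilyloxy)-3-methylbutyl]-2-methoxy-4,6-bis(methoxymethoxy)-5-(3-methylbut-2-en-1-yl)phenyl}-2-[4-(methoxymethoxy)phenyl]ethan-1-one
Conditions: 22, Pd2(dba)3 (cat.), Xantphos (cat.), NaOtBu, THF, 70 °C
Reagents that add atoms: none
Why: Palladium-catalysed α-arylation of the methyl ketone enolate (zerovalent palladium with a wide-bite-angle bisphosphine) should give the deoxybenzoin, mono-arylation being favoured because the product enolate is more hindered and more stabilised, while silyl ether, MOM ethers and alkene are inert to NaOtBu.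

Step 10
Reactants: 23 1-{3-[(2S)-2-(tert-butyldimethylsilyloxy)-3-methylbutyl]-2-methoxy-4,6-bis(methoxymethoxy)-5-(3-methylbut-2-en-1-yl)phenyl}-2-[4-(methoxymethoxy)phenyl]ethan-1-one
Product: 24 1-{3-[(2S)-2-(tert-butyldimethylsilyloxy)-3-methylbutyl]-2-methoxy-4,6-bis(methoxymethoxy)-5-(3-methylbut-2-en-1-yl)phenyl}-3-(dimethylamino)-2-[4-(methoxymethoxy)phenyl]prop-2-en-1-one
Conditions: DMF-DMA, toluene, 100 °C
Reagents that add atoms: N,N-dimethylformamide dimethyl acetal (DMF-DMA), COC(OC)N(C)C
Why: Condensation of the doubly activated methylene with the amide acetal (enaminone formation) adds the future C2 of the pyranone ring under neutral aprotic conditions while every hydroxyl group is still protected.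

Step 11
Reactants: 24 1-{3-[(2S)-2-(tert-butyldimethylsilyloxy)-3-methylbutyl]-2-methoxy-4,6-bis(methoxymethoxy)-5-(3-methylbut-2-en-1-yl)phenyl}-3-(dimethylamino)-2-[4-(methoxymethoxy)phenyl]prop-2-en-1-one
Product: 25 7-hydroxy-6-[(2S)-2-hydroxy-3-methylbutyl]-3-(4-hydroxyphenyl)-5-methoxy-8-(3-methylbut-2-en-1-yl)-4H-chromen-4-one (CNP0323282.1)
Conditions: HCl (3 M in MeOH), THF, 0 → 45 °C
Reagents that add atoms: none
Why: Acidic methanolysis should cleave the three MOM ethers and the silyl ether, and the freed C8a phenol should add to the enaminone carbon and expel dimethylamine (addition–elimination chromone ring closure); the C5 methyl ether leaves only one ortho oxygen able to close the ring, and the homobenzylic stereocentre cannot ionise or epimerise.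

Compound list
1 | 5-methoxyresorcinol | COc1cc(O)cc(O)c1 | starting material
2 | 1-methoxy-3,5-bis(methoxymethoxy)benzene | COCOc1cc(OC)cc(OCOC)c1 | intermediate
3 | prenyl bromide (1-bromo-3-methylbut-2-ene) | CC(C)=CCBr | starting material
4 | [4-methoxy-2,6-bis(methoxymethoxy)phenyl]lithium | [Li]c1c(OCOC)cc(OC)cc1OCOC | intermediate (not isolated)
5 | [4-methoxy-2,6-bis(methoxymethoxy)phenyl]copper | [Cu]c1c(OCOC)cc(OC)cc1OCOC | intermediate (not isolated)
6 | 5-methoxy-1,3-bis(methoxymethoxy)-2-(3-methylbut-2-en-1-yl)benzene | COc1cc(OCOC)c(CC=C(C)C)c(OCOC)c1 | intermediate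
7 | 2-(chloromethyl)-4,4,5,5-tetramethyl-1,3,2-dioxaborolane | ClCB1OC(C)(C)C(C)(C)O1 | starting material
8 | [6-methoxy-2,4-bis(methoxymethoxy)-3-(3-methylbut-2-en-1-yl)phenyl]lithium | COc1cc(OCOC)c(CC=C(C)C)c(OCOC)c1[Li] | intermediate (not isolated)
9 | lithium (chloromethyl)[6-methoxy-2,4-bis(methoxymethoxy)-3-(3-methylbut-2-en-1-yl)phenyl](pinacolato)borate | COc1cc(OCOC)c(CC=C(C)C)c(OCOC)c1[B-]1(CCl)OC(C)(C)C(C)(C)O1.[Li+] | intermediate (not isolated)
10 | 2-{[6-methoxy-2,4-bis(methoxymethoxy)-3-(3-methylbut-2-en-1-yl)phenyl]methyl}-4,4,5,5-tetramethyl-1,3,2-dioxaborolane (benzylic boronate, key-step precursor) | COc1cc(OCOC)c(CC=C(C)C)c(OCOC)c1CB1OC(C)(C)C(C)(C)O1 | intermediate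
11 | 2-methylpropan-1-ol | CC(C)CO | starting material
12 | 2-methylpropyl N,N-diisopropylcarbamate | CC(C)COC(=O)N(C(C)C)C(C)C | intermediate
13 | (S)-1-lithio-2-methylpropyl N,N-diisopropylcarbamate, as its (−)-sparteine complex (diamine not drawn) | CC(C)[C@H]([Li])OC(=O)N(C(C)C)C(C)C | intermediate (not isolated)
14 | lithium borate complex from 13 and 10, S at the carbamate-bearing carbon | CC(C)[C@H]([B-]1(Cc2c(OC)cc(OCOC)c(CC=C(C)C)c2OCOC)OC(C)(C)C(C)(C)O1)OC(=O)N(C(C)C)C(C)C.[Li+] | intermediate (not isolated)
15 | 2-{(2S)-1-[6-methoxy-2,4-bis(methoxymethoxy)-3-(3-methylbut-2-en-1-yl)phenyl]-3-methylbutan-2-yl}-4,4,5,5-tetramethyl-1,3,2-dioxaborolane (key-step product) | COc1cc(OCOC)c(CC=C(C)C)c(OCOC)c1C[C@H](B1OC(C)(C)C(C)(C)O1)C(C)C | intermediate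
16 | (2S)-1-[6-methoxy-2,4-bis(methoxymethoxy)-3-(3-methylbut-2-en-1-yl)phenyl]-3-methylbutan-2-ol | COc1cc(OCOC)c(CC=C(C)C)c(OCOC)c1C[C@H](O)C(C)C | intermediate
17 | tert-butyl{[(2S)-1-[6-methoxy-2,4-bis(methoxymethoxy)-3-(3-methylbut-2-en-1-yl)phenyl]-3-methylbutan-2-yl]oxy}dimethylsilane | COc1cc(OCOC)c(CC=C(C)C)c(OCOC)c1C[C@H](O[Si](C)(C)C(C)(C)C)C(C)C | intermediate
18 | N-methoxy-N-methylacetamide | CC(=O)N(C)OC | starting material
19 | {3-[(2S)-2-(tert-butyldimethylsilyloxy)-3-methylbutyl]-2-methoxy-4,6-bis(methoxymethoxy)-5-(3-methylbut-2-en-1-yl)phenyl}lithium | COc1c([Li])c(OCOC)c(CC=C(C)C)c(OCOC)c1C[C@H](O[Si](C)(C)C(C)(C)C)C(C)C | intermediate (not isolated)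
20 | lithium alkoxide of the tetrahedral adduct of 19 and 18 (new sp3 carbon undefined) | COc1c(C(C)([O-])N(C)OC)c(OCOC)c(CC=C(C)C)c(OCOC)c1C[C@H](O[Si](C)(C)C(C)(C)C)C(C)C.[Li+] | intermediate (not isolated)
21 | 1-{3-[(2S)-2-(tert-butyldimethylsilyloxy)-3-methylbutyl]-2-methoxy-4,6-bis(methoxymethoxy)-5-(3-methylbut-2-en-1-yl)phenyl}ethan-1-one | COc1c(C(C)=O)c(OCOC)c(CC=C(C)C)c(OCOC)c1C[C@H](O[Si](C)(C)C(C)(C)C)C(C)C | intermediate
22 | 1-bromo-4-(methoxymethoxy)benzene | COCOc1ccc(Br)cc1 | starting material
23 | 1-{3-[(2S)-2-(tert-butyldimethylsilyloxy)-3-methylbutyl]-2-methoxy-4,6-bis(methoxymethoxy)-5-(3-methylbut-2-en-1-yl)phenyl}-2-[4-(methoxymethoxy)phenyl]ethan-1-one (deoxybenzoin) | COc1c(C(=O)Cc2ccc(OCOC)cc2)c(OCOC)c(CC=C(C)C)c(OCOC)c1C[C@H](O[Si](C)(C)C(C)(C)C)C(C)C | intermediate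
24 | 1-{3-[(2S)-2-(tert-butyldimethylsilyloxy)-3-methylbutyl]-2-methoxy-4,6-bis(methoxymethoxy)-5-(3-methylbut-2-en-1-yl)phenyl}-3-(dimethylamino)-2-[4-(methoxymethoxy)phenyl]prop-2-en-1-one (enaminone, alkene geometry undefined) | COc1c(C(=O)C(=CN(C)C)c2ccc(OCOC)cc2)c(OCOC)c(CC=C(C)C)c(OCOC)c1C[C@H](O[Si](C)(C)C(C)(C)C)C(C)C | intermediate
25 | 7-hydroxy-6-[(2S)-2-hydroxy-3-methylbutyl]-3-(4-hydroxyphenyl)-5-methoxy-8-(3-methylbut-2-en-1-yl)-4H-chromen-4-one (CNP0323282.1) | COc1c(C[C@H](O)C(C)C)c(O)c(CC=C(C)C)c2occ(-c3ccc(O)cc3)c(=O)c12 | target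

Total step count: 11 steps.
Longest linear sequence: 10 steps (steps 1–3 and 5–11, from 5-methoxyresorcinol); step 4 is a one-step side branch.

Steps most likely to fail

Step 5. The borate complex may form incompletely or revert, the shift of the di-ortho-substituted benzyl group may lag behind decomposition of the carbenoid, the lithiated carbamate may lose configurational purity, or MgBr2 may strip a MOM ether. The fallback sets out from 6 and rejoins the route at 16. Compound 6 would be metalated as in step 3 to aryllithium 8. This would open purchased (R)-2-isopropyloxirane (SMILES C1[C@H](O1)C(C)C) at its unsubstituted carbon with BF3·OEt2 in THF at −78 °C (Lewis-acid-assisted epoxide opening by an aryllithium). The C–O bond at the stereocentre is not touched, so the R epoxide should give the S carbinol 16 directly (the descriptor changes only because the ring CH2 outranks isopropyl in the epoxide). No compound outside the list is made (F0).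

Step 9. Enolate coupling may be slow at the crowded, fully substituted aryl ketone, a second arylation may occur at the new methylene, or the aryl bromide may be reduced. The fallback sets out from 17 and rejoins the route at 23. Metalation of 17 as in step 8 (aryllithium 19) and a DMF quench would give the ring A benzaldehyde F1. Separately, purchased 4-(methoxymethoxy)benzaldehyde (COCOc1ccc(C=O)cc1) would be reduced with NaBH4 to [4-(methoxymethoxy)phenyl]methanol F2. This would be converted with MsCl, Et3N and LiCl into 1-(chloromethyl)-4-(methoxymethoxy)benzene F3, and then with magnesium in THF into [4-(methoxymethoxy)benzyl]magnesium chloride F4. Addition of F4 to F1 would give the secondary carbinol F5 as a mixture of epimers at the new carbon, and Dess–Martin oxidation would give deoxybenzoin 23.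

Step 11. Acid-promoted addition of the freed C7 hydroxyl to the prenyl alkene (chroman formation) or addition of HCl to that alkene may compete with complete cleavage of the MOM ethers. The fallback sets out from 23 and rejoins the route at 25. The aryl MOM ethers of 23 would be removed without protic acid by TMSOTf and 2,2'-bipyridyl in CH2Cl2 followed by water (silyl transfer through a pyridinium acetal; the phenols are released as silyl ethers and hydrolysed under neutral conditions), giving the triphenolic deoxybenzoin silyl ether F6. DMF-DMA in THF at 60 °C would then close the pyranone ring at the free C8a hydroxyl to give the 7-hydroxyisoflavone silyl ether F7. TBAF in THF would finally remove the silyl group to give 25.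

Further compounds
F0 | step 5 | none | none
F1 | step 9 | 3-[(2S)-2-(tert-butyldimethylsilyloxy)-3-methylbutyl]-2-methoxy-4,6-bis(methoxymethoxy)-5-(3-methylbut-2-en-1-yl)benzaldehyde | COc1c(C=O)c(OCOC)c(CC=C(C)C)c(OCOC)c1C[C@H](O[Si](C)(C)C(C)(C)C)C(C)C
F2 | step 9 | [4-(methoxymethoxy)phenyl]methanol | COCOc1ccc(CO)cc1
F3 | step 9 | 1-(chloromethyl)-4-(methoxymethoxy)benzene | COCOc1ccc(CCl)cc1
F4 | step 9 | [4-(methoxymethoxy)benzyl]magnesium chloride | COCOc1ccc(C[Mg]Cl)cc1
F5 | step 9 | 1-{3-[(2S)-2-(tert-butyldimethylsilyloxy)-3-methylbutyl]-2-methoxy-4,6-bis(methoxymethoxy)-5-(3-methylbut-2-en-1-yl)phenyl}-2-[4-(methoxymethoxy)phenyl]ethan-1-ol (carbinol carbon undefined) | COc1c(C(O)Cc2ccc(OCOC)cc2)c(OCOC)c(CC=C(C)C)c(OCOC)c1C[C@H](O[Si](C)(C)C(C)(C)C)C(C)C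
F6 | step 11 | 1-{3-[(2S)-2-(tert-butyldimethylsilyloxy)-3-methylbutyl]-4,6-dihydroxy-2-methoxy-5-(3-methylbut-2-en-1-yl)phenyl}-2-(4-hydroxyphenyl)ethan-1-one | COc1c(C(=O)Cc2ccc(O)cc2)c(O)c(CC=C(C)C)c(O)c1C[C@H](O[Si](C)(C)C(C)(C)C)C(C)C
F7 | step 11 | 6-[(2S)-2-(tert-butyldimethylsilyloxy)-3-methylbutyl]-7-hydroxy-3-(4-hydroxyphenyl)-5-methoxy-8-(3-methylbut-2-en-1-yl)-4H-chromen-4-one | COc1c(C[C@H](O[Si](C)(C)C(C)(C)C)C(C)C)c(O)c(CC=C(C)C)c2occ(-c3ccc(O)cc3)c(=O)c12
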